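**Retrosynthetic overview**
1. Target 6 (2,3-trans-3,4-cis diol) ⇐ C4–O bond re-formed under thermodynamic control (SN1 water exchange through quinone methide 5) from its 4α-epimer 4 ⇐ hydride reduction of dihydroflavonol 3.
2. 3 ⇐ ring C closed through the O1–C2 bond by 6-endo opening of the (αR,βS)-chalcone epoxide 2 by the 2'-OH; the C3–O bond comes from the asymmetric epoxidation.
3. 2 ⇐ xanthohumol 1, which already carries ring A (OMe, OH, prenyl), ring B and all 21 carbons; no C–C bond is made.
4. Ring order: rings A and B are bought; ring C is the only ring formed (step 1). C-2 and C-3 are set in step 1, C-4 in step 3.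

Assumption: xanthohumol, the main prenylated chalcone of hops, sold in bulk as enriched hop extract and as a pure reagent, is taken as a cheap commercial starting material.

Ligand in step 1: PiPr2 is the C2-symmetric N,N'-dioxide 1,1'-(propane-1,3-diyl)bis[2-(2,6-diisopropylphenylcarbamoyl)piperidine 1-oxide].

**Route**

Step 1
Reactants: 1 xanthohumol
Product: 3 (2R,3R)-5-O-methyl-8-prenylaromadendrin, via (αR,βS)-xanthohumol epoxide 2 (not isolated)
Conditions: Sc(OTf)3 (10 mol%), chiral PiPr2 (11 mol%) of the sense that gives 2, 30% aq H2O2 (1.3 equiv), THF, 0 °C; then 35 °C, 12 h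
Reagents that add atoms: hydrogen peroxide (OO)
Why: Proposed new method: a chelation-directed asymmetric Algar–Flynn–Oyamada-type oxidative cyclization, in which the free 2'-OH and the carbonyl of 1 bind the chiral complex of Sc(OTf)3 (Lewis acidic trivalent scandium) as a six-membered chelate that makes the electron-rich enone electrophilic enough and exposes one enantioface to conjugate delivery of Sc-bound hydroperoxide (Weitz–Scheffer epoxidation, which leaves the nucleophilic prenyl alkene alone) to give the (αR,βS)-epoxide 2 and so sets C-3 (R), after which the 2'-OH opens the Lewis-acid-activated 4-hydroxybenzylic C–O bond 6-endo with inversion at Cβ (or through the B-ring quinone methide to the more stable 2,3-trans product) and sets C-2 (R); the closest known reactions are the Sc(OTf)3/N,N'-dioxide-catalysed H2O2 epoxidation of simple chalcones and the acid-mediated cyclization of 2'-hydroxychalcone epoxides to trans-dihydroflavonols, neither shown on an unprotected polyphenolic 2'-hydroxychalcone nor merged into one enantioselective operation.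

Step 2
Reactants: 3 (2R,3R)-5-O-methyl-8-prenylaromadendrin
Product: 4 (2R,3S,4R)-5-O-methyl-8-prenylafzelechin-4α-ol
Conditions: NaBH4 (3 equiv), EtOH, 0 °C to rt; pH 7 buffer work-up, crude product used directly
Reagents that add atoms: none
Why: Borohydride 1,2-reduction of the aryl ketone leaves the prenyl alkene untouched and delivers hydride axially to the half-chair with 2-aryl and 3-OH equatorial, giving mainly the all-equatorial 4α-ol (C-4 R, 3,4-trans) as in the NaBH4 reduction of dihydroflavonols to 3,4-trans-leucoanthocyanidins, while C-2 and C-3 are unchanged.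

Step 3
Reactants: 4 (2R,3S,4R)-5-O-methyl-8-prenylafzelechin-4α-ol
Product: 6 (2R,3S,4S)-5-O-methyl-8-prenylafzelechin-4β-ol, via ring-A para-quinone methide 5 (not isolated)
Conditions: 0.05 M aq AcOH/MeCN (1:1), 2 mM, 40 °C, N2; HPLC control, recovered 4 recycled
Reagents that add atoms: water (O)
Why: Acid-catalysed SN1 exchange of the benzylic 4-OH (the epimerization known for 3,4-trans-leucoanthocyanidins) in which loss of water gives quinone methide 5 (C-4 cation stabilised by 5-OMe and 7-OH), water re-adds axially on the β face, and the pseudoaxial 4β-OH is free of peri strain with 5-OMe and cis to 3-OH, so the new C4–O bond settles on the 3,4-cis (4S) diol while C-2 and C-3 stay fixed.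

**Compound list**
1 | xanthohumol, (E)-1-[2,4-dihydroxy-6-methoxy-3-(3-methylbut-2-en-1-yl)phenyl]-3-(4-hydroxyphenyl)prop-2-en-1-one | COc1cc(O)c(CC=C(C)C)c(O)c1C(=O)/C=C/c1ccc(O)cc1 | starting material
2 | (αR,βS)-xanthohumol epoxide, [2,4-dihydroxy-6-methoxy-3-(3-methylbut-2-en-1-yl)phenyl][(2R,3S)-3-(4-hydroxyphenyl)oxiran-2-yl]methanone (trans-epoxide) | COc1cc(O)c(CC=C(C)C)c(O)c1C(=O)[C@@H]1O[C@H]1c1ccc(O)cc1 | intermediate
3 | (2R,3R)-5-O-methyl-8-prenylaromadendrin, (2R,3R)-3,7-dihydroxy-2-(4-hydroxyphenyl)-5-methoxy-8-(3-methylbut-2-en-1-yl)chroman-4-one (2,3-trans) | COc1cc(O)c(CC=C(C)C)c2c1C(=O)[C@H](O)[C@@H](c1ccc(O)cc1)O2 | intermediate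
4 | (2R,3S,4R)-5-O-methyl-8-prenylafzelechin-4α-ol, (2R,3S,4R)-2-(4-hydroxyphenyl)-5-methoxy-8-(3-methylbut-2-en-1-yl)chromane-3,4,7-triol (2,3-trans-3,4-trans) | COc1cc(O)c(CC=C(C)C)c2c1[C@@H](O)[C@H](O)[C@@H](c1ccc(O)cc1)O2 | intermediate
5 | ring-A para-quinone methide, (2R,3S)-3-hydroxy-2-(4-hydroxyphenyl)-5-methoxy-8-(3-methylbut-2-en-1-yl)-2,3-dihydro-7H-chromen-7-one | COC1=CC(=O)C(CC=C(C)C)=C2O[C@H](c3ccc(O)cc3)[C@@H](O)C=C12 | intermediate
6 | 5-O-methyl-8-prenylafzelechin-4β-ol, (2R,3S,4S)-2-(4-hydroxyphenyl)-5-methoxy-8-(3-methylbut-2-en-1-yl)chromane-3,4,7-triol (2,3-trans-3,4-cis) | COc1cc(O)c(CC=C(C)C)c2c1[C@H](O)[C@H](O)[C@@H](c1ccc(O)cc1)O2 | target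

**Totals**
Total step count: 3. Longest linear sequence: 3 steps.

**Steps most likely to fail**

Step 1 (the proposed new step) is the most likely to fail.
- The enone carries two donor rings and may react slowly.
- The other phenols may compete for the Sc(OTf)3 complex.
- Lewis-acid oxa-Michael closure of 1 to isoxanthohumol may compete.
- The epoxide may open 5-exo (aurone-type products) or undergo aroyl shift.
- The sense and level of induction are unknown. The enantiomer of the pipecolic ligand is chosen to deliver the (αR,βS)-epoxide.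

Fallback, known chemistry, sets out from 1 and comes back at 3. Compound 1 is alkylated with MOMCl and NaH in DMF at 0 °C to 2',4',4-tris-O-(methoxymethyl)xanthohumol F1. Juliá–Colonna epoxidation of this ordinary 2'-O-MOM chalcone (poly-L-leucine, urea–H2O2, DBU, THF, rt; nucleophilic oxidant, prenyl untouched) gives the tris-O-MOM (αR,βS)-epoxide F2. HCl in MeOH at 45 °C then removes the three MOM groups, and the freed 2'-OH opens the epoxide at the benzylic carbon to give 3.

Step 3 is the second most likely to fail.
- The C-4 cation can be trapped by C-6 of a second molecule, giving proanthocyanidin-type oligomers.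
- It can eliminate.
- The 4β:4α ratio at equilibrium may be modest.

Fallback, sets out from 3 and comes back at 6. C-4 is set kinetically by a catalyst at the reduction stage instead of by C–O exchange. Compound 3 is reduced by Noyori–Ikariya asymmetric transfer hydrogenation with RuCl(p-cymene)[(R,R)-TsDPEN] (2 mol%), HCO2H/Et3N 5:2, DMF, 30 °C. The (R,R) complex is the one that gives (R)-chroman-4-ol from chroman-4-one, which corresponds to the 4β-OH face here. The medium is base-free and leaves the prenyl alkene alone. New compound on this path: none F0.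

Step 2 is the third most likely to fail.
- The basic borohydride medium can open ring C of the 4'-hydroxy dihydroflavonol through its B-ring quinone methide.
- The 7-phenoxide makes the ketone a sluggish vinylogous carboxylate.

Fallback, sets out from 3 and comes back at 4. Both phenols are masked before the reduction. TBSCl/imidazole in DMF at 0 °C gives 7,4'-bis-O-TBS-5-O-methyl-8-prenylaromadendrin F3. NaBH4 in MeOH/THF at 0 °C gives the 7,4'-bis-O-TBS 3,4-trans-diol F4. TBAF buffered with AcOH in THF at 0 °C frees both phenols and returns 4.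

**Further compounds**
F1 | step 1 | 2',4',4-tris-O-(methoxymethyl)xanthohumol | COc1cc(OCOC)c(CC=C(C)C)c(OCOC)c1C(=O)/C=C/c1ccc(OCOC)cc1
F2 | step 1 | tris-O-MOM (αR,βS)-epoxide, [6-methoxy-2,4-bis(methoxymethoxy)-3-(3-methylbut-2-en-1-yl)phenyl][(2R,3S)-3-[4-(methoxymethoxy)phenyl]oxiran-2-yl]methanone | COc1cc(OCOC)c(CC=C(C)C)c(OCOC)c1C(=O)[C@@H]1O[C@H]1c1ccc(OCOC)cc1
F3 | step 2 | 7,4'-bis-O-TBS-5-O-methyl-8-prenylaromadendrin (2R,3R) | COc1cc(O[Si](C)(C)C(C)(C)C)c(CC=C(C)C)c2c1C(=O)[C@H](O)[C@@H](c1ccc(O[Si](C)(C)C(C)(C)C)cc1)O2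
F4 | step 2 | 7,4'-bis-O-TBS-5-O-methyl-8-prenylafzelechin-4α-ol (2R,3S,4R) | COc1cc(O[Si](C)(C)C(C)(C)C)c(CC=C(C)C)c2c1[C@@H](O)[C@H](O)[C@@H](c1ccc(O[Si](C)(C)C(C)(C)C)cc1)O2
F0 | step 3 | none | none
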